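- I started from a leftover: if the impurity, the limiting reagent of that pairing, took initiator mole for mole, its 0.32 mM left 0.310 mM of the 0.63 mM of initiator to begin chains.

| flask | free monomer | transfer agent | initiator | impurity | remark | time |
|---|---|---|---|---|---|---|
| cedar | 0.080 M | 1 mM | 0.63 mM | 0.32 mM | run made earlier |  |
| larch | 0.13 M | 1 mM | 0.63 mM | 0.32 mM | run made earlier |  |
| maple | 0.19 M | 1 mM | 0.63 mM | 0.32 mM | run made earlier |  |
| south-west | 0.10 M | 1.00 mM | 0.63 mM | 0.32 mM |  | 2.5 d |
| west | 0.20 M | 1.00 mM | 0.63 mM | 0.32 mM |  | 2.5 d |

- cedar (time / d: monomer in chains / %, free monomer / %): 0.625: 15.2, 85.1; 1.25: 40.4, 59.2; 2.08: 66.9, 33.7; 2.50: 75.7, 25.6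
- larch (time / d: monomer in chains / %, free monomer / %): 0.208: 4.3, 96.6; 0.500: 15.8, 84.3; 1.04: 41.0, 58.6; 2.50: 81.0, 18.8
- maple (time / d: monomer in chains / %, free monomer / %): 0.333: 10.4, 90.2; 0.833: 36.5, 63.8; 1.67: 68.7, 31.5; 2.50: 83.5, 16.1

(readings scatter by 0.5 percentage points)

- the average divides the monomer in chains by the number of chains begun, living and dead together
- the earlier runs do not show the number of chains; that part of a forecast is a guess

- which of the two ends with the longer chains by the average number of monomer units in a chain (chains begun, living or dead) ("neither" if they lie within 10%) (south-west / west / neither)
- average number of monomer units in a chain (chains begun, living or dead) at the end, south-west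
- average number of monomer units in a chain (chains begun, living or dead) at the end, west

- The earlier runs show no chain count, so this balance was my bet, and I also supposed that the transfer agent begins no new chains.
- I folded the givens into one number, the charge ratio G, the free monomer charged per unit of leftover initiator: 323 in south-west and 645 in west. G is the length chains would reach if they shared out the whole charge, so west stood at twice south-west.
- One number was not enough, since maple still held 16.1% free monomer at 2.50 d. I therefore multiplied G by x, the fraction in chains at the end, read from the runs with their scatter of 0.5 percentage points: 77.8% for south-west, between cedar and larch, and 83.5% for west, from maple.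
- My length n = xG came to 251 in south-west and 539 in west, so x left the order unchanged.
- The forecast also named west, but with 65 and 130, both below mine, and it said “The chain count is the guess”.
- South-west reached 293 and west 572, each above my n.

    free monomer + living end → monomer in chains + living end, rate k1*[living end]*[free monomer] (k = 130 /M/h)
    living end + transfer agent → dead chain (kL = 2.50 /M/h)
    free monomer + initiator → living end + monomer in chains (k = 0.590 /M/h)
    initiator + impurity → spent initiator A (k = 27000 /M/h)
    initiator + monomer in chains → spent initiator B (k = 0.0870 /M/h)

- In south-west as charged, initiator had a half-life of 0.080 h by the impurity step, against 11.7 h by the chain-starting step.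
- At 2.50 d south-west held 3.20 × 10⁻⁴ M of spent initiator A and 0% of its impurity, with 0.266 mM of chains begun and 4.97% of its initiator unused.
- The neighbour of west charged with 1.9 × 10⁻⁴ M of impurity had G = 455 and 92.3% in chains, so n = 420; that flask gave 455.

(The data were generated by integration from invented constants; noise was put on by code.)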